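**Plan**

- Retrosynthesis: cut the two prenyl–C5 bonds, then the C3–acyl bond, then in one event the C1–C8' bond together with the C7'–O bond, then the C1–C1' bond (reductive alkylation of phloroglucinol), then C2'–C3' (aldol). This leads back to (S)-limonene, whose ten carbons become C1'–C10'.
- Enabling feature: C1 is the alkylated carbon of a phloroglucinol, flanked by two equivalent C–O carbons. In the target the C7' hydroxyl stands 1,3-diaxial to the C6 carbonyl on ring C. A two-electron oxidation of the arene therefore lets C8' (the CH2 end of an isopropenyl group) bond to C1 while the C6 oxygen captures C7'.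
- Forward order: ring B (cyclopentane, aldol), arene joined at C1', ring C plus a temporary oxolane bridge (key step), acyl group at C3, bridge and silyl ether hydrolysed, gem-diprenyl at C5.
- Stereochemistry: C6' comes from (S)-limonene, C2' and C3' from the D-proline aldol, C7' and the spiro carbon C1 from the chair and bridge geometry of the key step. The bridge marks C6, so acylation (C3) and prenylation (C5) go to the correct flanks of C1.

Key step: step 5

Remark on locants and tautomers: ring A is C1 (spiro carbon), C2 (carbonyl next to the acyl-bearing C3), C4 (enol carbon), C5 (diprenyl carbon), C6 (ketone between C5 and C1). The monoterpene unit is C1' (CH2 on C1), C2' and C6' (ring-fusion CH), C3' (carbinol carbon of cyclopentane ring B), C4', C5', C7' (carbinol carbon of spiro cyclohexane ring C) and C8' (second CH2 on C1). Enolised β-polyketones are drawn in one tautomeric form.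

**Route**

Step 1
Reactants: 1 (S)-(−)-limonene
Product: 3 (3S)-6-oxo-3-(prop-1-en-2-yl)heptanal, via ozonide 2 (not isolated)
Conditions: O3 (about 1 equiv), CH2Cl2, −78 °C; then PPh3, −78 °C to rt
Reagents that add atoms: ozone, [O-][O+]=O
Why: Ozonolysis with reductive work-up: ozone should attack the more electron-rich trisubstituted ring alkene before the 1,1-disubstituted isopropenyl group when about one equivalent is used cold, and the stereocenter is not touched.

Step 2
Reactants: 3 (3S)-6-oxo-3-(prop-1-en-2-yl)heptanal
Product: 4 (1R,2S,5S)-2-hydroxy-2-methyl-5-(prop-1-en-2-yl)cyclopentane-1-carbaldehyde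
Conditions: D-proline (20 mol %), DMSO, rt
Reagents that add atoms: none
Why: Proline-catalysed intramolecular aldol addition (5-enolexo aldolisation): the aldehyde enamine should add to the methyl ketone through the transition state in which the carboxylic acid hydrogen-bonds the ketone oxygen, which places the new hydroxyl cis to the formyl group (C3' S); D-proline is the enantiomer whose preferred enamine face gives C2' R with the isopropenyl group of C6' trans to the formyl group, and the near-neutral conditions should leave the tertiary aldol undehydrated.

Step 3
Reactants: 4 (1R,2S,5S)-2-hydroxy-2-methyl-5-(prop-1-en-2-yl)cyclopentane-1-carbaldehyde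
Product: 5 (1R,2S,5S)-2-methyl-5-(prop-1-en-2-yl)-2-(triethylsilyloxy)cyclopentane-1-carbaldehyde
Conditions: TESOTf, 2,6-lutidine, CH2Cl2, −78 °C
Reagents that add atoms: triethylsilyl trifluoromethanesulfonate, CC[Si](CC)(CC)OS(=O)(=O)C(F)(F)F
Why: Silylation of a tertiary alcohol with a silyl triflate and a hindered pyridine base: the C3' oxygen is capped so that it cannot add to the oxidised arene in step 5, and the cold conditions should leave the enolisable aldehyde untouched.

Step 4
Reactants: 5 (1R,2S,5S)-2-methyl-5-(prop-1-en-2-yl)-2-(triethylsilyloxy)cyclopentane-1-carbaldehyde; 6 phloroglucinol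
Product: 8 2-{[(1R,2S,5S)-2-methyl-5-(prop-1-en-2-yl)-2-(triethylsilyloxy)cyclopentyl]methyl}benzene-1,3,5-triol, via quinone methide 7 (not isolated)
Conditions: 6 (3 equiv), Hantzsch ester (1.2 equiv), D-proline (20 mol %), EtOH, rt
Reagents that add atoms: none
Why: Knoevenagel condensation followed by transfer hydrogenation from the Hantzsch ester (three-component reductive alkylation): phloroglucinol should condense through a ring carbon to the ortho-quinone methide 7, which the dihydropyridine should reduce at C1' before it adds a second arene or tautomerises, the excess of 6 holds the reaction at monoalkylation, and C2' is already the more stable epimer.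

Step 5
Reactants: 8 2-{[(1R,2S,5S)-2-methyl-5-(prop-1-en-2-yl)-2-(triethylsilyloxy)cyclopentyl]methyl}benzene-1,3,5-triol
Product: 10 bridged enol ether dienone (spiro C1; C6–O–C7' oxolane bridge; ring A as 2-hydroxycyclohexa-2,5-dien-4-one; trans-fused rings B and C; C3' silyl ether), via tertiary carbocation 9 (not isolated)
Conditions: PhI(OAc)2 (1.05 equiv), (CF3)2CHOH/CH2Cl2 (1:4), 0.005 M, −40 to 0 °C
Reagents that add atoms: none
Why: Proposed new method: PhI(OAc)2 should oxidise the phloroglucinol by two electrons (an aryloxy derivative of trivalent iodine, then a phenoxenium ion that is an oxyallyl-type cation centred on the alkylated carbon C1), the CH2 terminus of the isopropenyl group should attack C1 in a 6-endo-trig cation–olefin closure that moves the charge to the tertiary carbon C7' (cation 9), and the oxygen of the ring-A carbon that stands axial on the new cyclohexane should trap it, giving the enol ether after loss of a proton; the closest known reaction types are the hypervalent-iodine oxidative dearomatisation of phenols with ipso attack of a tethered alkene and the oxidative formal (3+2) annulation of phenols or 1,3-diones with alkenes to dihydrofurans, neither of which has been shown on a 2-alkylphloroglucinol to give a bridged enol ether. Ring C should close through a chair transition state in which C3' and C5' of the trans-1,2-disubstituted cyclopentane are equatorial (trans-hydrindane), and the oxolane bridge closes by 1,3-diaxial capture, a five-membered ring that only a cis-diaxial pair can span. C7' is therefore set with its oxygen axial (anti to H-6', methyl equatorial, R) by the chair and the bridge, and the spiro carbon C1 is set relative to C7' because the oxygen-bridged ring-A carbon, the later C6, is necessarily the axial one. The two ortho carbons of the symmetric arene are equivalent, so no choice between the two flanks of C1 has to be made in the C–C bond-forming event, and the bridge records the outcome for steps 6 to 8. The selectivities needed are attack at C1 and not at the unsubstituted ring carbons (only C1 is within reach of a six-membered transition state), attack through the CH2 terminus (Markovnikov sense, tertiary and not primary cation), C–C bond formation before capture by oxygen (the only hydroxyl in reach, at C3', is silylated and the fluorinated alcohol is non-nucleophilic) and capture of the cation before elimination (intramolecular, five-membered). One equivalent of oxidant, high dilution and low temperature should limit a second oxidation of the enolic product.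

Step 6
Reactants: 10 bridged enol ether dienone; 11 isovaleryl chloride
Product: 13 3-isovaleryl bridged enol ether (β-triketone at C2–C3–C4; bridge and silyl ether intact), via enol ester 12 (not isolated)
Conditions: 11, Et3N, CH2Cl2, 0 °C; then DMAP (20 mol %), rt
Reagents that add atoms: none
Why: O-acylation of the vinylogous acid followed by DMAP-catalysed O-to-C acyl migration (the standard route to 2-acyl-1,3-diones): C3 is the only ring-A carbon between two free carbonyl groups because the C6 oxygen is held in the bridge, so the acyl group should enter next to the unbridged C2 carbonyl, which is what gives the spiro carbon the configuration of the target.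

Step 7
Reactants: 13 3-isovaleryl bridged enol ether
Product: 14 des-prenyl triketone diol (5-unsubstituted analogue of the target; free C3' and C7' hydroxyls)
Conditions: 2 M HCl (aq), THF, rt
Reagents that add atoms: water, O
Why: Acid hydrolysis of a vinylogous ester (enol-ether hydrolysis by protonation at C5 and addition of water at C6): the C6–O bond is cleaved on the acyl side, so C7' keeps its oxygen and configuration, and the same aqueous acid removes the triethylsilyl group from the C3' oxygen.

Step 8
Reactants: 14 des-prenyl triketone diol; 15 prenyl bromide
Product: 17 CNP0198642.4 (target), via monoprenyl triketone 16 (not isolated)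
Conditions: 15 (2.5 equiv), NaOMe, MeOH, 0 °C to rt
Reagents that add atoms: none
Why: Double C-alkylation of the enolised β-polyketone anion with prenyl bromide (the alkylation that builds the gem-diprenyl carbon of lupulone-type acylphloroglucinols): C5 is the only enolisable carbon left in ring A, so both prenyl groups should enter there, and no stereocenter forms because the two groups are identical.

**Compound list**

1 | (S)-(−)-limonene | CC1=CC[C@H](CC1)C(C)=C | starting material
2 | secondary ozonide of the ring alkene of limonene | CC12CC[C@@H](CC(OO1)O2)C(C)=C | intermediate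
3 | (3S)-6-oxo-3-(prop-1-en-2-yl)heptanal | O=CC[C@H](CCC(C)=O)C(C)=C | intermediate
4 | (1R,2S,5S)-2-hydroxy-2-methyl-5-(prop-1-en-2-yl)cyclopentane-1-carbaldehyde | O=C[C@@H]1[C@H](CC[C@]1(C)O)C(C)=C | intermediate
5 | (1R,2S,5S)-2-methyl-5-(prop-1-en-2-yl)-2-(triethylsilyloxy)cyclopentane-1-carbaldehyde | O=C[C@@H]1[C@H](CC[C@]1(C)O[Si](CC)(CC)CC)C(C)=C | intermediate
6 | phloroglucinol (benzene-1,3,5-triol) | Oc1cc(O)cc(O)c1 | starting material
7 | ortho-quinone methide (Knoevenagel adduct of 5 and 6) | OC1=CC(O)=CC(=O)C1=C[C@@H]1[C@H](CC[C@]1(C)O[Si](CC)(CC)CC)C(C)=C | intermediate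
8 | 2-{[(1R,2S,5S)-2-methyl-5-(prop-1-en-2-yl)-2-(triethylsilyloxy)cyclopentyl]methyl}benzene-1,3,5-triol | Oc1cc(O)c(C[C@@H]2[C@H](CC[C@]2(C)O[Si](CC)(CC)CC)C(C)=C)c(O)c1 | intermediate
9 | spirocyclic tertiary carbocation at C7' (ring C closed, ring A as dihydroxy dienone) | O=C1C=C(O)C=C(O)[C@]12C[C@@H]3[C@H](CC[C@]3(C)O[Si](CC)(CC)CC)[C+](C)C2 | intermediate
10 | bridged enol ether dienone (C6–O–C7' bridge, C7' oxygen axial, trans-fused rings B and C, C3' triethylsilyl ether) | O=C1C=C2[C@@]3(C[C@@H]4[C@H](CC[C@]4(C)O[Si](CC)(CC)CC)[C@](C)(O2)C3)C(O)=C1 | intermediate
11 | isovaleryl chloride (3-methylbutanoyl chloride) | CC(C)CC(Cl)=O | starting material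
12 | enol isovalerate of 10 (O-acyl at C2) | O=C1C=C2[C@@]3(C[C@@H]4[C@H](CC[C@]4(C)O[Si](CC)(CC)CC)[C@](C)(O2)C3)C(OC(=O)CC(C)C)=C1 | intermediate
13 | 3-isovaleryl bridged enol ether | O=C1C=C2[C@@]3(C[C@@H]4[C@H](CC[C@]4(C)O[Si](CC)(CC)CC)[C@](C)(O2)C3)C(O)=C1C(=O)CC(C)C | intermediate
14 | des-prenyl triketone diol (5-unsubstituted analogue of the target) | C1C(=O)[C@@]2(C[C@@H]3[C@H](CC[C@]3(C)O)[C@](C)(O)C2)C(=O)C(C(=O)CC(C)C)=C1O | intermediate
15 | prenyl bromide (1-bromo-3-methylbut-2-ene) | CC(C)=CCBr | starting material
16 | 5-monoprenyl triketone diol | CC(C)=CCC1C(=O)[C@@]2(C[C@@H]3[C@H](CC[C@]3(C)O)[C@](C)(O)C2)C(=O)C(C(=O)CC(C)C)=C1O | intermediate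
17 | CNP0198642.4 (spiro C1 S, C2' R, C3' S, C6' S, C7' R) | CC(C)=CCC1(CC=C(C)C)C(=O)[C@@]2(C[C@@H]3[C@H](CC[C@]3(C)O)[C@](C)(O)C2)C(=O)C(C(=O)CC(C)C)=C1O | target

Total step count: 8. Longest linear sequence: 8 steps (1 to 17).

**Steps most likely to fail**

Step 5 (proposed new method). The oxidised arene may couple with a second molecule at its unsubstituted carbons or be oxidised further. The tertiary cation may lose a proton before the carbonyl oxygen traps it. The silyl ether may be solvolysed in the acidic fluorinated solvent, after which its oxygen would add to C1. The fallback uses known chemistry and oxidises the alkene instead of the arene; it sets out from 5 and returns at 10. Dimethyldioxirane in acetone converts the isopropenyl group of 5 into the oxirane; both C7' epimers are expected, and the (2S)-oxirane, (1R,2S,5S)-2-methyl-5-[(2S)-2-methyloxiran-2-yl]-2-(triethylsilyloxy)cyclopentane-1-carbaldehyde F1, is separated and carried on. Reductive alkylation of 6 under the conditions of step 4 gives the epoxy alkylphloroglucinol F2. Cs2CO3 in warm DMF should then bring about an alkylative dearomatisation in which the phenolate carbon C1 opens the oxirane at its CH2 terminus (SN2, C7' retained), giving the spiro hydroxy trione F3 with the C7' hydroxyl axial. This closure has to pass through a non-chair transition state and may need heating. Acid-catalysed enol-ether formation between this hydroxyl and the syn-axial carbonyl (PPTS, 4 Å molecular sieves, benzene, 60 °C, the intramolecular form of the usual conversion of a 1,3-dione and an alcohol into a vinylogous ester) gives 10.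

Step 2. The aldol may dehydrate to the conjugated enal, the ketone enamine may react instead of the aldehyde enamine, or diastereocontrol may be weak. The fallback sets out from 3 and returns at 4. Piperidine and AcOH (aldol condensation) give the enal (5R)-2-methyl-5-(prop-1-en-2-yl)cyclopent-1-ene-1-carbaldehyde F4. Alkaline H2O2 in MeOH at 0 °C (Weitz–Scheffer epoxidation) should add oxygen anti to the isopropenyl group to give the epoxy aldehyde F5. SmI2 in THF/MeOH at −90 °C cleaves the C2'–O bond (reduction of an α,β-epoxy carbonyl compound to the aldol), and brief equilibration of the enolisable C2' with Et3N to its most stable epimer gives 4.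

Step 8. O-alkylation of the enolate oxygens may compete with C-alkylation, and the second alkylation at the hindered C5 may stall. The fallback sets out from 14 and returns at 17. A Tsuji–Trost double allylation with allyl methyl carbonate and Pd(PPh3)4 (zerovalent palladium), which alkylates soft β-dicarbonyl anions at carbon, gives the 5,5-diallyl triketone diol F6. Cross-metathesis with excess 2-methylbut-2-ene and the second-generation Grubbs catalyst RuCl2(=CHPh)(H2IMes)(PCy3) then turns both allyl groups into prenyl groups and gives 17.

**Further compounds**

F1 | step 5 | (1R,2S,5S)-2-methyl-5-[(2S)-2-methyloxiran-2-yl]-2-(triethylsilyloxy)cyclopentane-1-carbaldehyde | O=C[C@@H]1[C@H](CC[C@]1(C)O[Si](CC)(CC)CC)[C@]2(C)OC2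
F2 | step 5 | 2-{[(1R,2S,5S)-2-methyl-5-[(2S)-2-methyloxiran-2-yl]-2-(triethylsilyloxy)cyclopentyl]methyl}benzene-1,3,5-triol | Oc1cc(O)c(C[C@@H]2[C@H](CC[C@]2(C)O[Si](CC)(CC)CC)[C@]3(C)OC3)c(O)c1
F3 | step 5 | spiro hydroxy trione (ring C closed, axial C7' hydroxyl, C3' triethylsilyl ether, ring A as cyclohexane-1,3,5-trione) | O=C1CC(=O)C2(C[C@@H]3[C@H](CC[C@]3(C)O[Si](CC)(CC)CC)[C@](C)(O)C2)C(=O)C1
F4 | step 2 | (5R)-2-methyl-5-(prop-1-en-2-yl)cyclopent-1-ene-1-carbaldehyde | O=CC1=C(C)CC[C@@H]1C(C)=C
F5 | step 2 | 5-methyl-2-(prop-1-en-2-yl)-6-oxabicyclo[3.1.0]hexane-1-carbaldehyde (oxirane oxygen anti to the isopropenyl group) | O=C[C@@]12[C@H](CC[C@]1(C)O2)C(C)=C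
F6 | step 8 | 5,5-diallyl triketone diol (diallyl analogue of 17) | C=CCC1(CC=C)C(=O)[C@@]2(C[C@@H]3[C@H](CC[C@]3(C)O)[C@](C)(O)C2)C(=O)C(C(=O)CC(C)C)=C1O
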